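**Small charge.** A small charge of capture agent, 0.0320 M, meets 0.032 M of starting material in oak, birch and ash, which are one recipe read at three times.

| flask | starting material | capture agent | remark | time |
|---|---|---|---|---|
| delta | 0.032 M | 0.021 M | run made earlier |  |
| eta | 0.032 M | 0.048 M | run made earlier |  |
| gamma | 0.064 M | 0.032 M | run made earlier |  |
| oak | 0.032 M | 0.0320 M |  | 2.0 d |
| birch | 0.032 M | 0.0320 M |  | 4.0 d |
| ash | 0.032 M | 0.0320 M |  | 8.0 d |

| run | time / d | starting material / % | target / % | open intermediate / % | trapped intermediate / % | isomer of the product / % |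
|---|---|---|---|---|---|---|
| delta | 0.417 | 46.9 | 1.3 | 48.2 | 3.2 | 0.2 |
| delta | 0.833 | 22.0 | 4.6 | 62.8 | 10.6 | 0.5 |
| delta | 1.25 | 10.7 | 7.6 | 63.3 | 17.3 | 1.6 |
| delta | 1.67 | 4.8 | 9.1 | 59.6 | 23.8 | 2.9 |
| delta | 2.08 | 2.6 | 11.1 | 54.6 | 28.3 | 4.3 |
| delta | 2.50 | 1.3 | 12.2 | 48.5 | 32.5 | 6.0 |
| eta | 0.208 | 67.9 | 0.4 | 29.0 | 2.6 | 0 |
| eta | 0.333 | 54.7 | 1.0 | 38.7 | 5.7 | 0 |
| eta | 0.500 | 40.5 | 2.1 | 46.9 | 11.0 | 0.5 |
| eta | 0.833 | 22.2 | 3.5 | 51.9 | 22.0 | 0.8 |
| eta | 1.67 | 4.4 | 7.2 | 40.0 | 45.3 | 2.3 |
| eta | 2.50 | 0.9 | 8.4 | 27.1 | 58.9 | 4.5 |
| gamma | 0.208 | 68.2 | 0.6 | 29.3 | 1.9 | 0 |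
| gamma | 0.333 | 54.7 | 0.9 | 41.3 | 3.4 | 0.1 |
| gamma | 0.625 | 32.1 | 2.5 | 54.7 | 10.3 | 0 |
| gamma | 1.25 | 10.4 | 6.7 | 59.2 | 22.1 | 1.7 |
| gamma | 2.50 | 0.8 | 11.4 | 46.0 | 36.2 | 5.8 |

(standard deviation of a reading: 0.3 percentage points)



1. which of these there is most of at the end, counted by the starting material in it, oak (target / open intermediate / trapped intermediate / isomer of the product)
2. which of these there is most of at the end, counted by the starting material in it, birch (target / open intermediate / trapped intermediate / isomer of the product)
3. which of these there is most of at the end, counted by the starting material in it, ash (target / open intermediate / trapped intermediate / isomer of the product)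
4. the largest of these amounts at the end, in percent of the starting material charged, oak
5. the largest of these amounts at the end, in percent of the starting material charged, birch
6. the largest of these amounts at the end, in percent of the starting material charged, ash

**Fork constant.** I follow one molecule of open intermediate: it meets capture agent and becomes trapped intermediate, or it leaks to target and isomer of the product, which I count together as leak. Between two late readings of a run, I divide trapped gained by leak gained, then by the mean capture agent present, which is its charge minus what the trapped intermediate holds. Delta gives 117 M⁻¹, eta 122 M⁻¹ and gamma 120 M⁻¹. Their mean, 120 M⁻¹, is my fork constant, the odds of capture per molar of agent.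

**Bench rule.** The habit is to treat the agent as constant, pseudo-first-order. Oak's odds are then 3.83, a chance of capture of 79.3%. But that chance asks for 79.3% of the agent's charge, with agent over starting material at a ratio of 1.00, so the rule fails here.

**Ceiling.** With equal charges, the fraction of agent left, a, falls as exp(−odds × leak), and once the open intermediate has gone, leak equals a. Averaging a guess with what it returns, from 0.207 through 0.330, gives 0.306, so trapped intermediate stops near 69.4%. I commit to open intermediate leading in oak and trapped intermediate leading in birch and ash, with ash under that ceiling.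

**The result.** The forecast says open intermediate at 46% for oak, trapped intermediate at 54.5% for birch and trapped intermediate at 64% for ash, adding “Slow reversal of trapping can't be excluded”. The flask gives open intermediate at 45.6% in oak, trapped intermediate at 55.8% in birch and trapped intermediate at 65.4% in ash.

    starting material → open intermediate (k = 0.0760 h⁻¹)
    open intermediate → target (k = 0.00570 h⁻¹)
    open intermediate + capture agent → trapped intermediate (k = 0.660 M⁻¹ h⁻¹)
    target ⇌ isomer of the product (K = 29.0, k = 0.0160 h⁻¹)

**Reading time.** The difference in time is the main reason ash holds 5.91% open intermediate, against 45.6% without that difference, though trapped intermediate leads in ash. Left until 20.0 d, oak holds 68.6% trapped intermediate, against my ceiling of 69.4%. In ash, between 4.00 d and 8.00 d, the fork constant times the mean agent gives odds of 1.51, and the flask's own gains give 1.45.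

The earlier runs and the new flask come from a simulation with constants of no real substance.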